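Assumption: (2S)-hesperetin (aglycone of the citrus glycoside hesperidin) and methyl (R)-2,3-O-isopropylideneglycerate (from D-mannitol) are bought as single enantiomers.

**Retrosynthetic overview**
- Last step: ammonolysis of two aryl pivalates.
- The 1,4-dioxane ring is the only ring made and is closed last: a tethered secondary alcohol displaces the 4'-OMe of ring B under photoredox catalysis, forming the aryl C4'–O bond. Hesperetin's methyl ether thus fixes the regiochemistry and serves as the leaving group.
- The 3'-O–benzylic carbon bond comes from a Mitsunobu inversion between 7-O-pivaloylhesperetin and a syn aryl(dioxolanyl)carbinol, followed by acetonide removal.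
- The carbinol comes from D-glycerate acetonide: aryl ketone synthesis, then Felkin–Anh reduction.
- Rings A, B and C and the flavanone stereocentre are bought intact in (2S)-hesperetin; both dioxane stereocentres trace back to C2 of D-glyceric acid.

**Route**

Step 1
Reactants: 1 4-iodo-2-methoxyphenol
Product: 2 4-iodo-2-methoxyphenyl pivalate
Conditions: PivCl (1.1 equiv), Et3N, DMAP (cat.), CH2Cl2, 0 °C → rt
Reagents that add atoms: pivaloyl chloride CC(C)(C)C(Cl)=O
Why: DMAP-catalysed O-acylation of the phenol; the hindered pivalate survives the magnesium chemistry of step 2 and makes the vanillyl ring electron-poorer than ring B for step 6.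

Step 2
Reactants: 2 4-iodo-2-methoxyphenyl pivalate; 3 methyl (4R)-2,2-dimethyl-1,3-dioxolane-4-carboxylate
Product: 6 4-[(4R)-2,2-dimethyl-1,3-dioxolane-4-carbonyl]-2-methoxyphenyl pivalate, via Weinreb amide 4 (not isolated), via arylmagnesium chloride 5 (not isolated)
Conditions: flask a: 3, MeNH(OMe)·HCl (1.5 equiv), iPrMgCl (3.0 equiv), THF, –20 °C; flask b: 2 (1.3 equiv), iPrMgCl·LiCl, THF, –15 °C, 1 h; b cannulated into a, –15 → 0 °C; aq. NH4Cl
Reagents that add atoms: none
Why: Iodine–magnesium exchange (Knochel) gives an ester-tolerant aryl Grignard and the Weinreb ketone synthesis stops at the ketone because the chelated tetrahedral adduct collapses only on quench, so the bought dioxolane stereocentre is never exposed to base as an enolisable ketone.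

Step 3
Reactants: 6 4-[(4R)-2,2-dimethyl-1,3-dioxolane-4-carbonyl]-2-methoxyphenyl pivalate
Product: 7 4-{(R)-[(4R)-2,2-dimethyl-1,3-dioxolan-4-yl](hydroxy)methyl}-2-methoxyphenyl pivalate (syn carbinol)
Conditions: LiBH(s-Bu)3 (1.2 equiv), THF, –78 °C, 1 h; aq. NH4Cl (non-oxidative work-up); minor anti epimer removed by chromatography
Reagents that add atoms: none
Why: Felkin–Anh (polar, non-chelating) reduction: the bulky hydride attacks anti to the α C–O bond of the (R)-dioxolane and gives the (R)-carbinol (syn, expected dr ≥ 10:1), so the new centre is controlled by the bought one; the pivalate is inert at –78 °C.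

Step 4
Reactants: 8 (2S)-hesperetin
Product: 9 (2S)-5-hydroxy-2-(3-hydroxy-4-methoxyphenyl)-4-oxochroman-7-yl pivalate
Conditions: PivCl (1.05 equiv), iPr2NEt (1.1 equiv), THF, –20 → 0 °C
Reagents that add atoms: pivaloyl chloride CC(C)(C)C(Cl)=O
Why: Chemoselective O-acylation: 7-OH is the most acidic and least hindered phenol, 5-OH is chelated to the carbonyl and 3'-OH is flanked by OMe; with no free 4'-OH, C2 cannot racemise through a quinone methide under this mild base.

Step 5
Reactants: 7 syn carbinol (1.2 equiv); 9 (2S)-5-hydroxy-2-(3-hydroxy-4-methoxyphenyl)-4-oxochroman-7-yl pivalate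
Product: 11 (2S)-2-[3-({(1S,2R)-2,3-dihydroxy-1-[3-methoxy-4-(pivaloyloxy)phenyl]propyl}oxy)-4-methoxyphenyl]-5-hydroxy-4-oxochroman-7-yl pivalate, via acetonide ether 10 (not isolated)
Conditions: PPh3 (1.5 equiv), DIAD (1.5 equiv), THF, 0 °C → rt; then 2 M aq. HCl added to the same flask, rt
Reagents that add atoms: none
Why: Mitsunobu etherification: the only unchelated phenol of 9 (3'-OH) displaces the activated benzylic oxygen of 7 with inversion (R → S, giving the erythro ether), and dilute acid then hydrolyses the terminal acetonide without touching the esters, the aryl ether or the flavanone.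

Step 6
Reactants: 11 diol ether
Product: 12 (2S)-5-hydroxy-2-{(2R,3S)-2-(hydroxymethyl)-3-[3-methoxy-4-(pivaloyloxy)phenyl]-2,3-dihydro-1,4-benzodioxin-6-yl}-4-oxochroman-7-yl pivalate
Conditions: 3,6-di-tert-butyl-9-mesityl-10-phenylacridinium tetrafluoroborate (5 mol %), 450 nm LEDs, DCE/HFIP 4:1, 0.02 M, degassed, N2, 25 °C
Reagents that add atoms: none
Why: Proposed new method: photoredox cation-radical-accelerated nucleophilic aromatic substitution with a tethered secondary alcohol as nucleophile and methoxide as leaving group — the excited acridinium (about +2.0 V vs SCE) oxidises the 3',4'-dialkoxy ring B (estimated +1.4 V; the pivaloyloxy-anisole ring at about +1.8 V and the acylated ring A are harder to oxidise, and a hole formed there relaxes to ring B), the C2-OH of the side chain adds ipso at C4' (the alkoxy carbon para to the alkyl group, where the radical cation carries most positive charge; six-membered closure), the acridinyl radical reduces the σ-adduct and HFIP-assisted loss of MeOH rearomatises to the 1,4-benzodioxane; neither carbinol C–O bond is broken, so the (1S,2R) centres of 11 become the (3S,2R) cis centres of 12, and the anaerobic, base-free medium closes off C–H etherification and benzylic deprotonation at flavanone C2; the closest known reaction type is acridinium-photocatalysed SNAr of methoxyarenes with azoles, amines or ammonia (C–O to C–N), not shown intramolecularly with an alcohol to build a benzodioxane.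

Step 7
Reactants: 12 dipivalate
Product: 13 isocisilandrin, (2S)-5,7-dihydroxy-2-[(2R,3S)-3-(4-hydroxy-3-methoxyphenyl)-2-(hydroxymethyl)-2,3-dihydro-1,4-benzodioxin-6-yl]chroman-4-one
Conditions: NH3 (7 N in MeOH), argon, 0 °C → rt
Reagents that add atoms: none
Why: Ammonolysis of the two aryl pivalates (nucleophilic acyl substitution) under weakly basic, oxygen-free conditions that do not open the flavanone (4'-O is alkylated) and do not ionise the cis benzylic aryl ether.

**Compound list**

1 | 4-iodo-2-methoxyphenol | COc1cc(I)ccc1O | starting material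
2 | 4-iodo-2-methoxyphenyl pivalate | COc1cc(I)ccc1OC(=O)C(C)(C)C | intermediate
3 | methyl (4R)-2,2-dimethyl-1,3-dioxolane-4-carboxylate | COC(=O)[C@H]1COC(C)(C)O1 | starting material
4 | (4R)-N-methoxy-N,2,2-trimethyl-1,3-dioxolane-4-carboxamide (Weinreb amide, not isolated) | CON(C)C(=O)[C@H]1COC(C)(C)O1 | intermediate
5 | [3-methoxy-4-(pivaloyloxy)phenyl]magnesium chloride, LiCl complex (not isolated) | COc1cc([Mg]Cl)ccc1OC(=O)C(C)(C)C | intermediate
6 | 4-[(4R)-2,2-dimethyl-1,3-dioxolane-4-carbonyl]-2-methoxyphenyl pivalate | COc1cc(C(=O)[C@H]2COC(C)(C)O2)ccc1OC(=O)C(C)(C)C | intermediate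
7 | 4-{(R)-[(4R)-2,2-dimethyl-1,3-dioxolan-4-yl](hydroxy)methyl}-2-methoxyphenyl pivalate | O[C@H](c1ccc(OC(=O)C(C)(C)C)c(OC)c1)[C@H]1COC(C)(C)O1 | intermediate
8 | (2S)-hesperetin | COc1ccc([C@@H]2CC(=O)c3c(O)cc(O)cc3O2)cc1O | starting material
9 | (2S)-5-hydroxy-2-(3-hydroxy-4-methoxyphenyl)-4-oxochroman-7-yl pivalate | COc1ccc([C@@H]2CC(=O)c3c(O)cc(OC(=O)C(C)(C)C)cc3O2)cc1O | intermediate
10 | (2S)-2-[3-({(S)-[(4R)-2,2-dimethyl-1,3-dioxolan-4-yl][3-methoxy-4-(pivaloyloxy)phenyl]methyl}oxy)-4-methoxyphenyl]-5-hydroxy-4-oxochroman-7-yl pivalate (not isolated) | COc1ccc([C@@H]2CC(=O)c3c(O)cc(OC(=O)C(C)(C)C)cc3O2)cc1O[C@@H](c1ccc(OC(=O)C(C)(C)C)c(OC)c1)[C@H]1COC(C)(C)O1 | intermediate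
11 | (2S)-2-[3-({(1S,2R)-2,3-dihydroxy-1-[3-methoxy-4-(pivaloyloxy)phenyl]propyl}oxy)-4-methoxyphenyl]-5-hydroxy-4-oxochroman-7-yl pivalate | COc1ccc([C@@H]2CC(=O)c3c(O)cc(OC(=O)C(C)(C)C)cc3O2)cc1O[C@@H](c1ccc(OC(=O)C(C)(C)C)c(OC)c1)[C@H](O)CO | intermediate
12 | (2S)-5-hydroxy-2-{(2R,3S)-2-(hydroxymethyl)-3-[3-methoxy-4-(pivaloyloxy)phenyl]-2,3-dihydro-1,4-benzodioxin-6-yl}-4-oxochroman-7-yl pivalate | COc1cc([C@@H]2Oc3cc([C@@H]4CC(=O)c5c(O)cc(OC(=O)C(C)(C)C)cc5O4)ccc3O[C@@H]2CO)ccc1OC(=O)C(C)(C)C | intermediate
13 | isocisilandrin | COc1cc([C@@H]2Oc3cc([C@@H]4CC(=O)c5c(O)cc(O)cc5O4)ccc3O[C@@H]2CO)ccc1O | target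

**Totals and risks**

Total step count: 7. Longest linear sequence: 6 steps (steps 1, 2, 3, 5, 6 and 7, starting from 1).

Most likely to fail, in order:

Step 6, the new photochemical ring closure. It can fail through ipso attack at C3' (a five-membered spiro adduct that would migrate the aryl group between the two side-chain oxygens), through closure by the primary alcohol to a seven-membered ring, through loss of the benzylic hydrogen at flavanone C2 from the radical cation, or simply through low quantum efficiency. The fallback uses known chemistry only, sets out from 7 and comes back at 12. Commercial (2S)-eriodictyol F1 is pivaloylated at 7-OH as in step 4 to give 7-O-pivaloyl-(2S)-eriodictyol F2. Mitsunobu coupling of F2 with 7 (inversion, as in step 5) gives both catechol mono-ethers, and the 3'-O-ether F3 (4'-OH free) is separated by chromatography. PhNTf2 and K2CO3 in acetone convert F3 into the 4'-triflate F4, and 2 M aq. HCl in THF removes the acetonide to give the diol triflate F5. A known intramolecular aryl C–O coupling (Pd(OAc)2, 2-(di-tert-butylphosphino)-1,1'-binaphthyl, K3PO4, toluene, 60 °C) then closes the dioxane ring with retention at the carbinol carbon and delivers 12. The cost is the regioisomer separation that the hesperetin methyl ether avoids in the main route.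

Step 5, the Mitsunobu reaction at an α-branched benzylic carbinol with an ortho-substituted phenol. It can suffer elimination to the enol ether, partial ionisation that erodes the inversion, or poor conversion. The fallback sets out from 7 and comes back at 11, replacing the Mitsunobu reaction by a cyclic sulfate opening. Aqueous AcOH (80 %, 40 °C) gives the threo triol F6, and TBSCl with imidazole silylates the primary hydroxyl to give the silyl ether diol F7. SOCl2 and Et3N give the cyclic sulfite F8, and RuCl3 (cat.) with NaIO4 oxidises it to the cyclic sulfate F9. The 3'-phenoxide of 9 (Cs2CO3, MeCN, rt) opens F9 at the benzylic carbon with inversion to give the sulfate monoester F10. Catalytic H2SO4 in wet THF then hydrolyses the sulfate ester and the silyl ether to 11.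

Step 2, the telescoped Weinreb/aryl-Grignard ketone synthesis. It can fail through attack on the pivalate, incomplete exchange, over-addition or epimerisation next to the ketone. The fallback sets out from 2 (through 5) and comes back at 6. The Grignard reagent 5 is added to commercial (R)-2,3-O-isopropylideneglyceraldehyde F11 (THF, –78 °C) to give the epimeric carbinols F12, and Dess–Martin periodinane (NaHCO3, CH2Cl2) oxidises both epimers to the ketone 6.

**Further compounds**

F1 | step 6 | (2S)-eriodictyol | Oc1ccc([C@@H]2CC(=O)c3c(O)cc(O)cc3O2)cc1O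
F2 | step 6 | 7-O-pivaloyl-(2S)-eriodictyol | Oc1ccc([C@@H]2CC(=O)c3c(O)cc(OC(=O)C(C)(C)C)cc3O2)cc1O
F3 | step 6 | 3'-O-{(S)-[(4R)-2,2-dimethyl-1,3-dioxolan-4-yl][3-methoxy-4-(pivaloyloxy)phenyl]methyl} ether of F2 | Oc1ccc([C@@H]2CC(=O)c3c(O)cc(OC(=O)C(C)(C)C)cc3O2)cc1O[C@@H](c1ccc(OC(=O)C(C)(C)C)c(OC)c1)[C@H]1COC(C)(C)O1
F4 | step 6 | 4'-triflate of F3 | FC(F)(F)S(=O)(=O)Oc1ccc([C@@H]2CC(=O)c3c(O)cc(OC(=O)C(C)(C)C)cc3O2)cc1O[C@@H](c1ccc(OC(=O)C(C)(C)C)c(OC)c1)[C@H]1COC(C)(C)O1
F5 | step 6 | diol triflate (acetonide of F4 removed) | FC(F)(F)S(=O)(=O)Oc1ccc([C@@H]2CC(=O)c3c(O)cc(OC(=O)C(C)(C)C)cc3O2)cc1O[C@@H](c1ccc(OC(=O)C(C)(C)C)c(OC)c1)[C@H](O)CO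
F6 | step 5 | 4-[(1R,2R)-1,2,3-trihydroxypropyl]-2-methoxyphenyl pivalate | O[C@H](c1ccc(OC(=O)C(C)(C)C)c(OC)c1)[C@H](O)CO
F7 | step 5 | 4-[(1R,2R)-3-(tert-butyldimethylsilyloxy)-1,2-dihydroxypropyl]-2-methoxyphenyl pivalate | O[C@H](c1ccc(OC(=O)C(C)(C)C)c(OC)c1)[C@H](O)CO[Si](C)(C)C(C)(C)C
F8 | step 5 | trans cyclic sulfite of F7 (sulfur epimers) | COc1cc([C@H]2OS(=O)O[C@@H]2CO[Si](C)(C)C(C)(C)C)ccc1OC(=O)C(C)(C)C
F9 | step 5 | trans cyclic sulfate of F7 | COc1cc([C@H]2OS(=O)(=O)O[C@@H]2CO[Si](C)(C)C(C)(C)C)ccc1OC(=O)C(C)(C)C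
F10 | step 5 | cesium sulfate monoester of the silylated erythro ether | COc1ccc([C@@H]2CC(=O)c3c(O)cc(OC(=O)C(C)(C)C)cc3O2)cc1O[C@@H](c1ccc(OC(=O)C(C)(C)C)c(OC)c1)[C@@H](CO[Si](C)(C)C(C)(C)C)OS(=O)(=O)[O-].[Cs+]
F11 | step 2 | (R)-2,3-O-isopropylideneglyceraldehyde | O=C[C@H]1COC(C)(C)O1
F12 | step 2 | 4-{[(4R)-2,2-dimethyl-1,3-dioxolan-4-yl](hydroxy)methyl}-2-methoxyphenyl pivalate (carbinol epimers) | OC(c1ccc(OC(=O)C(C)(C)C)c(OC)c1)[C@H]1COC(C)(C)O1
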